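## Structural features

The target is a 2-arylchromane in which ring A (a phloroglucinol-type benzene ring, C4a to C8a) is fused to ring C (a dihydropyran made of O1, C2, C3 and C4), and ring B (a catechol) sits on C2. C2 and C3 are neighbouring stereocentres, both R, with the aryl group on C2 and the oxygen on C3 on the same face (cis), and C4 is a methylene between C3 and C4a. Two 3,4,5-trihydroxybenzoyl groups are present, one as the ester of the secondary alcohol on C3 and one as the aryl ester of O5, while O7, O3' and O4' stay free. The molecule is fragile: nine free phenols oxidise easily, the O5 aryl ester is an activated ester open to solvolysis and acyl transfer, and C2 can epimerise through a quinone methide once O4' is free and base is present. The real difficulty is twofold: O5 must be told apart from O7 on a ring A that derives from a symmetric triol, and the cis-(2R,3R) pair must be set beside an oxygenated benzylic carbon. The key step exploits the fact that ring A carries O1 on C8a and C4 on C4a on adjacent carbons, with O5 on C5 next to C4a; this is the pattern a 3-oxygenated benzyne acquires when a C=O unit adds across its triple bond, and the O5 group both steers the addition and arrives already distinct from O7. A second useful feature is that C3 can be held at the ketone level, which makes C2 epimerisable so that one reduction can fix both stereocentres.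

## Logic of the disconnections

22 ⇒ 21. The nine benzyl O–CH2 bonds are cut last. Hydrogenolysis is the one unmasking that the free polyphenol, the aryl ester on O5 and the C2 centre all tolerate, and it removes every protecting group at once. The forward step must be neutral and free of alcohol and base.

21 ⇒ 19 + 20. Both acyl–oxygen bonds, at O3 and at O5, are cut together. In 19 exactly these two hydroxyl groups are free and O7, O3' and O4' are benzylated, so two molecules of the one acid 20 supply both esters in a single operation. The forward step must fully acylate a phenol and a hindered axial secondary alcohol.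

19 ⇒ 18. The C3–H bond is cut, which returns C3 to a ketone. In 18 the hydrogen on C2 is α to that ketone, benzylic and α to O1, so C2 can epimerise and racemic 18 is sufficient. The forward step needs epimerisation faster than reduction, hydride delivery opposite to the C2 aryl group (cis), and a catalyst that selects one carbonyl face.

18 ⇒ 17. No skeletal bond is cut. The C3 ketone is traced to an enol ether and the O5 phenol to an acetal ether, both opened by one acid treatment. The gain is that the key step delivers C3 directly at the oxidation level the reduction needs. The forward step must be mild and air-free, because 18 is enolisable and ring A is a strong nucleophile.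

17 ⇒ 8 + 13. Three bonds are cut: O1–C8a, C4–C4a and O1–C2. O1 and C4 are the aldehyde group of 13, C2 and C3 its alkene, and ring A the aryne latent in 8. The cut is made here because it removes ring C completely and leaves two achiral pieces in which O5 (acetal) and O7 (benzyl) are already different. The forward step demands addition of the carbonyl oxygen to C8a and not to C4a, tolerance of fluoride by every group, and an alkene geometry in 13 that keeps the aryl group outside the closing triene. Two design decisions follow. In 13 the enol oxygen carries ethyl, not a second acetal, so that 13 comes in three steps from a purchasable phosphonate and only one formaldehyde-releasing group remains beside the nucleophilic ring A of 17. On O5 of 8 the acetal ether is kept, because a sulfonate there would be expelled by the carbanion at C4a (a second aryne), a silyl ether would not survive fluoride, and an acyl or carbamoyl group could migrate to C4a.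

13 ⇒ 12 ⇒ 11 ⇒ 9 + 10. The C2=C3 double bond is cut by olefination, after two adjustments of oxidation level at C4. This reduces the ring B fragment to a commercial aldehyde. The forward olefination must favour the Z isomer (aryl trans to the carbonyl carbon).

8 ⇒ 7 ⇒ 6 ⇒ 5 ⇒ 3 ⇒ 2 ⇒ 1. The S–O bond of the triflate, the O–CH2 bond of the acetal, the two carbamates, the C–Si bond and the O-benzyl bond are cut in turn. The C–Si bond is cut at the stage of 3, where two identical carbamates flank the only doubly activated C–H, so symmetry decides the position of silicon. The acetal is placed before the triflate, so that no phenoxide ever sits beside silicon with a triflate on the other side. The price is two statistical mono-etherifications (1 to 2, 6 to 7) and neutral handling of the electron-rich arylsilane 6.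

## Other disconnections considered

Alternative 1: The cut is C2–C3, with ring C reached only later by enlarging a five-membered ring. In the forward key step the diazo ester A2 is decomposed by Rh2(PTTL)4, dirhodium tetrakis(N-phthaloyl-tert-leucinate), in the enantiomeric form that leads to (2R). The carbenoid carbon (the future C3) inserts into a benzylic C–H bond of the O1–CH2–aryl ether; this is properly a C–H insertion, not an insertion into the O–CH2 bond. It forms C2–C3 and the cis-dihydrobenzofuran A1, whose ester carbon is the future C4. In its favour, a catalytic asymmetric C–C bond formation would fix the absolute configuration at C2 and a cis relationship in the key step itself; on this point the alternative is the better, since the chosen key step creates no stereochemical information. Against it, A1 is not yet the target ring: the ester must be reduced and activated, ring A must shift from C3 to C4 through an aryl-bridged cation, and an oxygen must enter at C3 with a steric course that ends cis-(2R,3R), and that migration is the uncertain part. A2 is also a hindered, doubly ortho-substituted aryldiazoacetate, and it needs three different oxygen substituents on ring A. In comparison, the two plans are equal on structure in the need for a differentiated ring A; on mechanism a concerted metal-carbenoid insertion stands against a pericyclic cascade; on step economy the chosen plan is ahead, with four steps after its key step against clearly more here.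

Alternative 2: The cuts are C4a–C8a, C5–C6 and C7–C8, so that ring A itself is assembled. In the forward key step [Rh(cod)2]BF4 with BINAP joins the tethered diyne A4 (a silyl ynol ether and an ethynyl ether linked through C4, C3, C2 and O1) with benzyl ethynyl ether A5 in a [2+2+2] cycloaddition, closing rings A and C together to give A3. In its favour, three C–C bonds and two rings form in one step, and both stereocentres are set beforehand in open-chain chemistry, so no late stereochemical risk remains; on this point the alternative is the better. O5 and O7 are distinguished simply by which ynol ether carries which group, which is at least the equal of the chosen plan. The end game is also equal: removal of the acetal and the silyl group from A3 gives 19, followed by the same two steps. Against it, A4 is long to make and delicate, since an ethynyl ether of a secondary benzylic alcohol and a silyl ynol ether are both prone to hydrolysis and ketene chemistry. The intermolecular partner A5 must insert in one orientation, or the benzyloxy group lands on C6, and the chirality of BINAP has no task, as no stereocentre is formed. In comparison, on mechanism a metallacycle-mediated cycloaddition whose regiochemistry rests on electronic bias stands against an aryne addition whose regiochemistry rests on a well-understood inductive effect; on step economy the alternative is shorter after its key step by one operation at most and much longer before it.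

Alternative 3: The cuts are O1–C2 and C3–C4. In the forward key step a chiral BINOL-derived phosphoric acid dehydrates the ortho-hydroxybenzyl alcohol A7 to the ortho-quinone methide A9, which adds the Z enol gallate A8 in an oxa-Diels–Alder reaction to give A6. A6 carries nine benzyl ethers, so it is correctly a nona-O-benzyl (not octa-O-benzyl) digallate, and it is identical with 21. In its favour, this is the most convergent plan: all carbons, both gallates and both stereocentres arrive in one step and only hydrogenolysis remains, so on step economy it is clearly better than the chosen plan. The cis relationship follows stereospecifically from the Z alkene, which is also better than relying on a reduction. Against it, A9 has no substituent on its methide carbon, the case in which ion-pair control by a chiral acid has least to hold on to. The regiochemistry is ambiguous: as an enol ester A8 should bond its aryl-bearing carbon to C4, whereas the target needs it to react as a styrene, with the acyloxy-bearing carbon going to C4. A7 holds an aryl ester next to a free benzylic alcohol and a free phenol, an invitation to acyl migration, making A7 requires the same O5/O7 differentiation as 8, and A8 is not trivial to prepare. In comparison, the plans are equal on structure in what ring A demands; on mechanism this plan concentrates regio-, diastereo- and enantiocontrol in one uncertain step, while the chosen plan spreads them over an inductively controlled aryne addition and a separate reduction.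

Key step: step 10

Assumptions:
- Ethyl 2-(diethoxyphosphoryl)-2-ethoxyacetate (10) and 3,4,5-tris(benzyloxy)benzoic acid (20) are taken as purchasable.
- Step 13 consumes two molecules of 20 per molecule of 19, one for each ester.
- The hand of the ligand in step 12 is a model-based prediction. The C2 side of the ketone (aryl- and oxygen-bearing) is assumed to take the place that the aryl group of an aryl ketone takes with this catalyst, so that the (R,R) ligand gives (3R). If the preference of this ketone class is the reverse, the mirror-image complex is used.
- Compounds 15, 17 and 18 are racemic and are drawn without configuration at the sp3 carbon concerned.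

## Route

Step 1
Reactants: 1 phloroglucinol
Product: 2 5-(benzyloxy)benzene-1,3-diol
Conditions: BnBr (0.5 equiv), K2CO3, DMF, 0 °C → rt
Reagents that add atoms: benzyl bromide, BrCc1ccccc1
Why: Williamson etherification of one of three equivalent phenols; with the triol in excess the mono-ether should be the main ether, the surplus triol is washed out with water, and the outcome is statistical by nature.

Step 2
Reactants: 2 5-(benzyloxy)benzene-1,3-diol
Product: 3 5-(benzyloxy)-1,3-phenylene bis(diethylcarbamate)
Conditions: ClC(O)NEt2 (2.4 equiv), K2CO3, MeCN, reflux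
Reagents that add atoms: diethylcarbamoyl chloride, CCN(CC)C(=O)Cl
Why: O-Carbamoylation of both phenols; the two identical carbamates are the strongest ortho-directing groups on the ring and prepare the next step.

Step 3
Reactants: 3 5-(benzyloxy)-1,3-phenylene bis(diethylcarbamate)
Product: 5 5-(benzyloxy)-2-(trimethylsilyl)-1,3-phenylene bis(diethylcarbamate), via aryllithium 4 (not isolated)
Conditions: s-BuLi, TMEDA, THF, −78 °C; then Me3SiCl, −78 °C → rt
Reagents that add atoms: chlorotrimethylsilane, C[Si](C)(C)Cl
Why: Directed ortho-metalation; the C–H flanked by two carbamates is the only doubly activated position, so symmetry fixes the site, and at −78 °C the aryllithium 4 should be silylated before a carbamoyl shift (anionic Fries rearrangement) or benzylic deprotonation can compete.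

Step 4
Reactants: 5 5-(benzyloxy)-2-(trimethylsilyl)-1,3-phenylene bis(diethylcarbamate)
Product: 6 5-(benzyloxy)-2-(trimethylsilyl)benzene-1,3-diol
Conditions: LiAlH4, THF, 0 °C → reflux; aq. sodium potassium tartrate work-up (pH 7–8)
Reagents that add atoms: none
Why: Reductive cleavage of aryl carbamates by hydride attack at the carbonyl group frees both phenols while the aryl–silicon bond and the benzyl ether are inert; a near-neutral work-up avoids ipso-protodesilylation of the very electron-rich arylsilane.

Step 5
Reactants: 6 5-(benzyloxy)-2-(trimethylsilyl)benzene-1,3-diol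
Product: 7 5-(benzyloxy)-3-(methoxymethoxy)-2-(trimethylsilyl)phenol
Conditions: NaH (1.0 equiv), MOMCl (1.0 equiv), THF/DMF, 0 °C
Reagents that add atoms: chloromethyl methyl ether, COCCl
Why: Mono-alkylation of a symmetric diol through its mono-sodium salt (Williamson-type acetal ether formation); the distribution is statistical, the bis-ether is separated and recovered 6 is recycled, and the aprotic basic medium keeps the carbon–silicon bond intact.

Step 6
Reactants: 7 5-(benzyloxy)-3-(methoxymethoxy)-2-(trimethylsilyl)phenol
Product: 8 5-(benzyloxy)-3-(methoxymethoxy)-2-(trimethylsilyl)phenyl trifluoromethanesulfonate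
Conditions: NaH, PhNTf2, THF, 0 °C → rt
Reagents that add atoms: N-phenylbis(trifluoromethanesulfonimide), O=S(=O)(N(c1ccccc1)S(=O)(=O)C(F)(F)F)C(F)(F)F
Why: Triflation of the remaining phenoxide with a mild triflyl donor that tolerates the acetal; because the acetal went on first, no phenoxide sits beside silicon opposite a triflate, so a carbon-to-oxygen silyl shift (Brook rearrangement) cannot release the aryne early.

Step 7
Reactants: 9 3,4-bis(benzyloxy)benzaldehyde; 10 ethyl 2-(diethoxyphosphoryl)-2-ethoxyacetate
Product: 11 ethyl (Z)-3-[3,4-bis(benzyloxy)phenyl]-2-ethoxyprop-2-enoate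
Conditions: NaH, THF, 0 °C → rt
Reagents that add atoms: none
Why: Horner–Wadsworth–Emmons olefination of an aromatic aldehyde with an α-alkoxy phosphonoacetate; the Z isomer (aryl trans to the ester, cis to ethoxy) is the less strained and should predominate, the E isomer being removed by chromatography or crystallisation.

Step 8
Reactants: 11 ethyl (Z)-3-[3,4-bis(benzyloxy)phenyl]-2-ethoxyprop-2-enoate
Product: 12 (Z)-3-[3,4-bis(benzyloxy)phenyl]-2-ethoxyprop-2-en-1-ol
Conditions: i-Bu2AlH, CH2Cl2, −78 °C; aq. sodium potassium tartrate
Reagents that add atoms: none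
Why: 1,2-Reduction of the conjugated ester to the allylic alcohol by i-Bu2AlH at low temperature; enol ether and benzyl ethers are inert, and the neutral tartrate work-up protects the acid-labile enol ether.

Step 9
Reactants: 12 (Z)-3-[3,4-bis(benzyloxy)phenyl]-2-ethoxyprop-2-en-1-ol
Product: 13 (Z)-3-[3,4-bis(benzyloxy)phenyl]-2-ethoxyprop-2-enal
Conditions: MnO2, CH2Cl2, rt
Reagents that add atoms: none
Why: Selective oxidation of an allylic alcohol by MnO2 under neutral conditions, which should leave the enol ether and its geometry untouched.

Step 10
Reactants: 8 5-(benzyloxy)-3-(methoxymethoxy)-2-(trimethylsilyl)phenyl trifluoromethanesulfonate; 13 (Z)-3-[3,4-bis(benzyloxy)phenyl]-2-ethoxyprop-2-enal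
Product: 17 7-(benzyloxy)-2-[3,4-bis(benzyloxy)phenyl]-3-ethoxy-5-(methoxymethoxy)-2H-chromene (racemic), via aryne 14 (not isolated), via benzoxete 15 (not isolated), via ortho-quinone methide 16 (not isolated)
Conditions: CsF, MeCN, rt → 40 °C, argon (13 in excess)
Reagents that add atoms: none
Why: Fluoride attacks silicon in 8 and triflate leaves, giving the 3-alkoxybenzyne 14. The carbonyl oxygen of 13 adds to C8a, the aryne carbon remote from the O5 acetal, and the carbanion at C4a closes onto the carbonyl carbon, a formal [2+2] cycloaddition to benzoxete 15. Thermal four-electron ring opening of 15 breaks the O–C4 bond and gives the ortho-quinone methide 16, an oxatriene O1=C8a–C4a=C4–C3=C2. Ring C then closes by thermal disrotatory oxa-6π electrocyclisation, which forms O1–C2 and restores the aromaticity of ring A. The closest known reaction type is the cascade of arynes with α,β-unsaturated aldehydes to 2H-chromenes; the α-ethoxy group is an added spectator on C3. C2 is the only new stereocentre and forms with no controlling element, racemic on purpose, because step 12 resets it. The selectivity needed is regiochemical: the σ-withdrawing O5 substituent beside the triple bond makes C8a the electrophilic terminus and stabilises charge at C4a, and the Z geometry of 13 keeps the aryl group on the outside of the closing triene. Preference for the carbonyl oxygen over the enol ether double bond is helped by the excess of 13 and the slow release of 14.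

Step 11
Reactants: 17 7-(benzyloxy)-2-[3,4-bis(benzyloxy)phenyl]-3-ethoxy-5-(methoxymethoxy)-2H-chromene (racemic)
Product: 18 7-(benzyloxy)-2-[3,4-bis(benzyloxy)phenyl]-5-hydroxychroman-3-one (racemic)
Conditions: 2 M aq. HCl, THF/MeOH, 45 °C, degassed
Reagents that add atoms: water, O
Why: Acid-catalysed hydrolysis: protonation of the enol ether at C4 and capture of the C3 oxocarbenium ion by water give the ketone and ethanol, and the aryl acetal on O5 is cleaved in the same medium while benzyl ethers persist; methanol takes up the formaldehyde, exclusion of air protects the enolisable ketone, and 18 is carried on crude.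

Step 12
Reactants: 18 7-(benzyloxy)-2-[3,4-bis(benzyloxy)phenyl]-5-hydroxychroman-3-one (racemic)
Product: 19 (2R,3R)-7-(benzyloxy)-2-[3,4-bis(benzyloxy)phenyl]chromane-3,5-diol
Conditions: RuCl(p-cymene)[(R,R)-TsDPEN] (2 mol %), HCO2H/DBU, DMF, 40 °C, argon
Reagents that add atoms: none
Why: Asymmetric transfer hydrogenation with dynamic kinetic resolution: the amine base epimerises C2 through the enolate, the bifunctional ruthenium hydride reduces C3 from the face opposite to the C2 aryl group (cis), and the (R,R) ligand is expected to select the Si face of the carbonyl, so that the (2R) ketone is the one consumed and C2 and C3 are both set as R.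

Step 13
Reactants: 19 (2R,3R)-7-(benzyloxy)-2-[3,4-bis(benzyloxy)phenyl]chromane-3,5-diol; 20 3,4,5-tris(benzyloxy)benzoic acid
Product: 21 (2R,3R)-7-(benzyloxy)-2-[3,4-bis(benzyloxy)phenyl]chromane-3,5-diyl bis[3,4,5-tris(benzyloxy)benzoate]
Conditions: 20 (3 equiv in all), DCC (3 equiv), DMAP (0.5 equiv), CH2Cl2, 0 °C → rt
Reagents that add atoms: 3,4,5-tris(benzyloxy)benzoic acid as the second molar equivalent of 20, O=C(O)c1cc(OCc2ccccc2)c(OCc2ccccc2)c(OCc2ccccc2)c1
Why: Carbodiimide esterification with DMAP as acyl-transfer catalyst (Steglich esterification) should acylate both the phenol O5 and the axial secondary alcohol O3, one molecule of 20 being consumed for each ester and each condensation giving one molecule of the urea; neither stereocentre takes part.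

Step 14
Reactants: 21 (2R,3R)-7-(benzyloxy)-2-[3,4-bis(benzyloxy)phenyl]chromane-3,5-diyl bis[3,4,5-tris(benzyloxy)benzoate]
Product: 22 epicatechin 3,5-di-O-gallate, (2R,3R)-2-(3,4-dihydroxyphenyl)-7-hydroxychromane-3,5-diyl bis(3,4,5-trihydroxybenzoate)
Conditions: H2 (1 atm), Pd(OH)2/C, THF/EtOAc, rt
Reagents that add atoms: none
Why: Hydrogenolysis of nine benzyl ethers over Pd(OH)2/C in a neutral, non-nucleophilic solvent; the two esters, the cyclic C2–O1 ether and both stereocentres are expected to survive, and the absence of base and alcohol protects the O5 aryl ester.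

## Compound list

1 | phloroglucinol (benzene-1,3,5-triol) | Oc1cc(O)cc(O)c1 | starting material
2 | 5-(benzyloxy)benzene-1,3-diol | Oc1cc(O)cc(OCc2ccccc2)c1 | intermediate
3 | 5-(benzyloxy)-1,3-phenylene bis(diethylcarbamate) | CCN(CC)C(=O)Oc1cc(OCc2ccccc2)cc(OC(=O)N(CC)CC)c1 | intermediate
4 | [4-(benzyloxy)-2,6-bis(diethylcarbamoyloxy)phenyl]lithium | [Li]c1c(OC(=O)N(CC)CC)cc(OCc2ccccc2)cc1OC(=O)N(CC)CC | intermediate (not isolated)
5 | 5-(benzyloxy)-2-(trimethylsilyl)-1,3-phenylene bis(diethylcarbamate) | CCN(CC)C(=O)Oc1cc(OCc2ccccc2)cc(OC(=O)N(CC)CC)c1[Si](C)(C)C | intermediate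
6 | 5-(benzyloxy)-2-(trimethylsilyl)benzene-1,3-diol | C[Si](C)(C)c1c(O)cc(OCc2ccccc2)cc1O | intermediate
7 | 5-(benzyloxy)-3-(methoxymethoxy)-2-(trimethylsilyl)phenol | COCOc1cc(OCc2ccccc2)cc(O)c1[Si](C)(C)C | intermediate
8 | 5-(benzyloxy)-3-(methoxymethoxy)-2-(trimethylsilyl)phenyl trifluoromethanesulfonate | COCOc1cc(OCc2ccccc2)cc(OS(=O)(=O)C(F)(F)F)c1[Si](C)(C)C | intermediate
9 | 3,4-bis(benzyloxy)benzaldehyde | O=Cc1ccc(OCc2ccccc2)c(OCc2ccccc2)c1 | starting material
10 | ethyl 2-(diethoxyphosphoryl)-2-ethoxyacetate | CCOC(=O)C(OCC)P(=O)(OCC)OCC | starting material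
11 | ethyl (Z)-3-[3,4-bis(benzyloxy)phenyl]-2-ethoxyprop-2-enoate | CCO/C(C(=O)OCC)=C\c1ccc(OCc2ccccc2)c(OCc2ccccc2)c1 | intermediate
12 | (Z)-3-[3,4-bis(benzyloxy)phenyl]-2-ethoxyprop-2-en-1-ol | CCO/C(CO)=C\c1ccc(OCc2ccccc2)c(OCc2ccccc2)c1 | intermediate
13 | (Z)-3-[3,4-bis(benzyloxy)phenyl]-2-ethoxyprop-2-enal | CCO/C(C=O)=C\c1ccc(OCc2ccccc2)c(OCc2ccccc2)c1 | intermediate
14 | 5-(benzyloxy)-3-(methoxymethoxy)benzyne (1,2-didehydrobenzene) | COCOC1=CC(OCc2ccccc2)=CC#C1 | intermediate (not isolated)
15 | 5-(benzyloxy)-2-{(Z)-2-[3,4-bis(benzyloxy)phenyl]-1-ethoxyethenyl}-3-(methoxymethoxy)-2H-benzo[b]oxete (racemic) | COCOc1cc(OCc2ccccc2)cc2OC(/C(OCC)=C/c3ccc(OCc4ccccc4)c(OCc4ccccc4)c3)c12 | intermediate (not isolated)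
16 | (6Z)-3-(benzyloxy)-6-{(2Z)-3-[3,4-bis(benzyloxy)phenyl]-2-ethoxyprop-2-en-1-ylidene}-5-(methoxymethoxy)cyclohexa-2,4-dien-1-one | COCOC1=CC(OCc2ccccc2)=CC(=O)/C1=C\C(OCC)=C\c1ccc(OCc2ccccc2)c(OCc2ccccc2)c1 | intermediate (not isolated)
17 | 7-(benzyloxy)-2-[3,4-bis(benzyloxy)phenyl]-3-ethoxy-5-(methoxymethoxy)-2H-chromene (racemic) | CCOC1=Cc2c(OCOC)cc(OCc3ccccc3)cc2OC1c1ccc(OCc2ccccc2)c(OCc2ccccc2)c1 | intermediate
18 | 7-(benzyloxy)-2-[3,4-bis(benzyloxy)phenyl]-5-hydroxychroman-3-one (racemic) | O=C1Cc2c(O)cc(OCc3ccccc3)cc2OC1c1ccc(OCc2ccccc2)c(OCc2ccccc2)c1 | intermediate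
19 | (2R,3R)-7-(benzyloxy)-2-[3,4-bis(benzyloxy)phenyl]chromane-3,5-diol | Oc1cc(OCc2ccccc2)cc2c1C[C@@H](O)[C@@H](c1ccc(OCc3ccccc3)c(OCc3ccccc3)c1)O2 | intermediate
20 | 3,4,5-tris(benzyloxy)benzoic acid | O=C(O)c1cc(OCc2ccccc2)c(OCc2ccccc2)c(OCc2ccccc2)c1 | starting material
21 | (2R,3R)-7-(benzyloxy)-2-[3,4-bis(benzyloxy)phenyl]chromane-3,5-diyl bis[3,4,5-tris(benzyloxy)benzoate] | O=C(Oc1cc(OCc2ccccc2)cc2c1C[C@@H](OC(=O)c1cc(OCc3ccccc3)c(OCc3ccccc3)c(OCc3ccccc3)c1)[C@@H](c1ccc(OCc3ccccc3)c(OCc3ccccc3)c1)O2)c1cc(OCc2ccccc2)c(OCc2ccccc2)c(OCc2ccccc2)c1 | intermediate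
22 | epicatechin 3,5-di-O-gallate, (2R,3R)-2-(3,4-dihydroxyphenyl)-7-hydroxychromane-3,5-diyl bis(3,4,5-trihydroxybenzoate) | O=C(Oc1cc(O)cc2c1C[C@@H](OC(=O)c1cc(O)c(O)c(O)c1)[C@@H](c1ccc(O)c(O)c1)O2)c1cc(O)c(O)c(O)c1 | target

## Step count and least certain steps

Total: 14 steps (six to 8, three to 13, then five). Longest linear sequence: 11 steps (steps 1 to 6 and 10 to 14).

Step 10 (key step). The most likely failure is consumption of the aryne by routes other than carbonyl addition: cycloaddition or ene reaction with the electron-rich enol ether double bond of 13 or of product 17, or self-reaction of the aryne if the α-alkoxy enal proves a sluggish oxygen nucleophile. Loss of regiocontrol is the less likely problem. The fallback sets out from 8 and 9 and returns at 18. 8 is treated with CsF in DMF, so that the aryne inserts into the formamide C=O with the same regiochemistry, and aqueous work-up gives 4-(benzyloxy)-2-hydroxy-6-(methoxymethoxy)benzaldehyde F1. 9 is condensed with nitromethane (Henry reaction with dehydration, NH4OAc/AcOH) to (E)-1,2-bis(benzyloxy)-4-(2-nitroethenyl)benzene F2. F1 and F2 are joined with DABCO by oxa-Michael addition, intramolecular Henry reaction and dehydration to 7-(benzyloxy)-2-[3,4-bis(benzyloxy)phenyl]-5-(methoxymethoxy)-3-nitro-2H-chromene F3. TiCl3 in aqueous HCl/THF then converts the nitroalkene into the ketone and removes the acetal in the same acidic medium, giving 18.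

Step 12. Two processes may fail. Epimerisation of C2 may be slower than hydride transfer, so that the reduction becomes a simple kinetic resolution that stalls or erodes diastereo- and enantiopurity. The facial preference of the catalyst for this non-conjugated ketone may also be weak or opposite to the model (the mirror-image ligand answers only the second point). The fallback sets out from 18 and returns at 19: substrate-controlled reduction with LiB(s-Bu)3H in THF at −78 °C, where hydride enters opposite to the C2 aryl group, gives racemic cis-7-(benzyloxy)-2-[3,4-bis(benzyloxy)phenyl]chromane-3,5-diol F4. Its enantiomers are separated by preparative chromatography on a chiral stationary phase, and the (2R,3R) half is 19.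

Step 11. The acid needed for the aryl acetal may also drive electrophilic substitution of the phloroglucinol-type ring A by formaldehyde or by the protonated ketone of a second molecule, and the enol of 18 may be oxidised toward a flavylium salt. The fallback sets out from 17 and returns at 19, and changes the order of unmasking so that O5 is freed only when no ketone is present. Very dilute acid at 0 °C (0.1 M HCl, THF) hydrolyses only the enol ether, giving 7-(benzyloxy)-2-[3,4-bis(benzyloxy)phenyl]-5-(methoxymethoxy)chroman-3-one F5. The reduction of step 12 is applied to F5 and gives (2R,3R)-7-(benzyloxy)-2-[3,4-bis(benzyloxy)phenyl]-5-(methoxymethoxy)chroman-3-ol F6. The acetal is then cleaved on this robust alcohol (aq. HCl/MeOH, 45 °C) to give 19.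

Step 5 (with step 4). The free diol 6 is an extremely electron-rich arylsilane. Ipso-protonation with loss of silicon during work-up or chromatography is the likely failure, and the mono-etherification is statistical on material that is already four steps old. The fallback sets out from 2 and returns at 7, and moves the desymmetrisation in front of the silylation. 2 is mono-alkylated (NaH, MOMCl) to 3-(benzyloxy)-5-(methoxymethoxy)phenol F7. F7 is carbamoylated (ClC(O)NEt2, K2CO3) to 3-(benzyloxy)-5-(methoxymethoxy)phenyl diethylcarbamate F8. Directed ortho-metalation (s-BuLi, TMEDA, −78 °C, then Me3SiCl) should occur between the carbamate and the chelating acetal ether, giving 5-(benzyloxy)-3-(methoxymethoxy)-2-(trimethylsilyl)phenyl diethylcarbamate F9; the open point of this fallback is the preference for that position over the one between carbamate and benzyl ether. LiAlH4 then cleaves the carbamate and gives 7.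

## Further compounds

F1 | step 10 | 4-(benzyloxy)-2-hydroxy-6-(methoxymethoxy)benzaldehyde | COCOc1cc(OCc2ccccc2)cc(O)c1C=O
F2 | step 10 | (E)-1,2-bis(benzyloxy)-4-(2-nitroethenyl)benzene | O=[N+]([O-])/C=C/c1ccc(OCc2ccccc2)c(OCc2ccccc2)c1
F3 | step 10 | 7-(benzyloxy)-2-[3,4-bis(benzyloxy)phenyl]-5-(methoxymethoxy)-3-nitro-2H-chromene (racemic) | COCOc1cc(OCc2ccccc2)cc2OC(c3ccc(OCc4ccccc4)c(OCc4ccccc4)c3)C([N+](=O)[O-])=Cc12
F4 | step 12 | racemic cis-7-(benzyloxy)-2-[3,4-bis(benzyloxy)phenyl]chromane-3,5-diol | Oc1cc(OCc2ccccc2)cc2c1C[C@@H](O)[C@@H](c1ccc(OCc3ccccc3)c(OCc3ccccc3)c1)O2.Oc1cc(OCc2ccccc2)cc2c1C[C@H](O)[C@H](c1ccc(OCc3ccccc3)c(OCc3ccccc3)c1)O2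
F5 | step 11 | 7-(benzyloxy)-2-[3,4-bis(benzyloxy)phenyl]-5-(methoxymethoxy)chroman-3-one (racemic) | COCOc1cc(OCc2ccccc2)cc2OC(c3ccc(OCc4ccccc4)c(OCc4ccccc4)c3)C(=O)Cc12
F6 | step 11 | (2R,3R)-7-(benzyloxy)-2-[3,4-bis(benzyloxy)phenyl]-5-(methoxymethoxy)chroman-3-ol | COCOc1cc(OCc2ccccc2)cc2c1C[C@@H](O)[C@@H](c1ccc(OCc3ccccc3)c(OCc3ccccc3)c1)O2
F7 | step 5 | 3-(benzyloxy)-5-(methoxymethoxy)phenol | COCOc1cc(O)cc(OCc2ccccc2)c1
F8 | step 5 | 3-(benzyloxy)-5-(methoxymethoxy)phenyl diethylcarbamate | CCN(CC)C(=O)Oc1cc(OCOC)cc(OCc2ccccc2)c1
F9 | step 5 | 5-(benzyloxy)-3-(methoxymethoxy)-2-(trimethylsilyl)phenyl diethylcarbamate | CCN(CC)C(=O)Oc1cc(OCc2ccccc2)cc(OCOC)c1[Si](C)(C)C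
A1 | alternative 1 | methyl cis-6-(benzyloxy)-2-[3,4-bis(benzyloxy)phenyl]-4-[(triisopropylsilyl)oxy]-2,3-dihydrobenzofuran-3-carboxylate | COC(=O)[C@@H]1c2c(O[Si](C(C)C)(C(C)C)C(C)C)cc(OCc3ccccc3)cc2O[C@@H]1c1ccc(OCc2ccccc2)c(OCc2ccccc2)c1
A2 | alternative 1 | methyl 2-[4-(benzyloxy)-2-{[3,4-bis(benzyloxy)benzyl]oxy}-6-[(triisopropylsilyl)oxy]phenyl]-2-diazoacetate | COC(=O)C(=[N+]=[N-])c1c(O[Si](C(C)C)(C(C)C)C(C)C)cc(OCc2ccccc2)cc1OCc1ccc(OCc2ccccc2)c(OCc2ccccc2)c1
A3 | alternative 2 | 7,3',4'-tri-O-benzyl-3-O-(methoxymethyl)-5-O-(triisopropylsilyl)epicatechin | CC(C)[Si](Oc1cc(OCc2ccccc2)cc2c1C[C@@H](OCOC)[C@@H](c1ccc(OCc3ccccc3)c(OCc3ccccc3)c1)O2)(C(C)C)C(C)C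
A4 | alternative 2 | triisopropyl({(4R,5R)-5-[3,4-bis(benzyloxy)phenyl]-5-(ethynyloxy)-4-(methoxymethoxy)pent-1-yn-1-yl}oxy)silane | CC(C)[Si](OC#CC[C@@H](OCOC)[C@@H](c1ccc(OCc2ccccc2)c(OCc2ccccc2)c1)OC#C)(C(C)C)C(C)C
A5 | alternative 2 | benzyl ethynyl ether | C#COCc1ccccc1
A6 | alternative 3 | nona-O-benzyl epicatechin 3,5-di-O-gallate (identical with 21) | O=C(Oc1cc(OCc2ccccc2)cc2c1C[C@@H](OC(=O)c1cc(OCc3ccccc3)c(OCc3ccccc3)c(OCc3ccccc3)c1)[C@@H](c1ccc(OCc3ccccc3)c(OCc3ccccc3)c1)O2)c1cc(OCc2ccccc2)c(OCc2ccccc2)c(OCc2ccccc2)c1
A7 | alternative 3 | 5-(benzyloxy)-3-hydroxy-2-(hydroxymethyl)phenyl 3,4,5-tris(benzyloxy)benzoate | OCc1c(O)cc(OCc2ccccc2)cc1OC(=O)c1cc(OCc2ccccc2)c(OCc2ccccc2)c(OCc2ccccc2)c1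
A8 | alternative 3 | (Z)-2-[3,4-bis(benzyloxy)phenyl]ethenyl 3,4,5-tris(benzyloxy)benzoate | O=C(O/C=C\c1ccc(OCc2ccccc2)c(OCc2ccccc2)c1)c1cc(OCc2ccccc2)c(OCc2ccccc2)c(OCc2ccccc2)c1
A9 | alternative 3 | 3-(benzyloxy)-6-methylidene-5-oxocyclohexa-1,3-dien-1-yl 3,4,5-tris(benzyloxy)benzoate | C=C1C(=O)C=C(OCc2ccccc2)C=C1OC(=O)c1cc(OCc2ccccc2)c(OCc2ccccc2)c(OCc2ccccc2)c1
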